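## The problem

The ring is numbered C1 (hept-1-enyl-bearing), C2 (CH2OH-bearing), C3 (OH), C4 and C5 (oxirane carbons, C5 quaternary) and C6 (OH). The target is a single cyclohexene with a cis-fused oxirane across C4–C5, so the difficulty is the density of substitution, not ring fusion. Every ring carbon is functionalised, and three carbon branches must be placed: the (E)-heptenyl group on C1 (a diene with C1=C2), the hydroxymethyl group on C2 and the (E)-2-methylbut-2-enoic acid chain on quaternary C5. The four stereocentres C3–C6 are contiguous, and since the oxirane ties C4 to C5, three relationships remain: the absolute sense of the epoxide, C3–OH cis to the oxirane oxygen and C6–OH trans to it. Once present, the oxirane oxygen differentiates the faces of both flanking carbons and can control C6 and C3 if these are made from carbonyl groups. Nothing in the molecule can control the oxirane itself, which must come from an enantioselective reaction. The finished molecule is fragile: a trans-β-hydroxy epoxide (C6/C5) that can undergo Payne migration in base, allylic carbinols and an oxirane that ionise in acid, a diene open to oxidants and metathesis catalysts, and a free acid. The enabling feature is that C3 and C6 are para-related oxygen-bearing carbons on a ring whose other positions carry only carbon substituents (C1, C2, C5) or hydrogen (C4). At the hydroquinone monoether oxidation level this is a 4-methoxyphenol whose six carbons can be assembled in one step from an alkenyl carbene complex (C3, C2, C1), a terminal alkyne (C4, C5) and a carbonyl ligand (C6).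

## Retrosynthesis

**Side chain.** Acid 21 is traced to enal 20, and 20 to triol 18 and methacrolein 19 by cutting C2'=C3' of the chain (cross-metathesis). This keeps an inert allyl group on C5 through all organometallic and hydride steps. The aldehyde level is preferred to an ester because an ester would have to be saponified next to the trans-β-hydroxy epoxide, whereas 20 is oxidised to 21 under weakly acidic conditions. The forward step must engage only the monosubstituted alkene of 18 and give the E-enal.

**Carbinols.** The C3–H and C6–H bonds are removed in turn: 18 from enone 17 (reduction at C3), 17 from dimethyl ketal 16 (hydrolysis), and 16 from epoxy ketone 15 (reduction at C6). Both carbinols then come under control of the oxirane. Keeping the C3 carbonyl masked while C6 is reduced lets each reduction use the reagent suited to its sense (C6 trans, C3 cis). Compound 15 has two stereocentres instead of four. The forward reductions must be 1,2-selective and facially selective in opposite senses.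

**Oxirane and ketal.** The two oxirane C–O bonds are cut: 15 comes from cross-conjugated dienone 14 by nucleophilic epoxidation of the C4=C5 enone. Dienone 14 comes from silyl ether 13, and 13 from phenol 12 by oxidative ketalisation at C3. A quinone monoketal is the only oxidation level at which C4=C5 is electrophilic, C3 and C6 stay differentiated, and C2=C1 (fully substituted β-carbon) is protected by its own substitution. Compound 12 is achiral and aromatic. The forward epoxidation must set the absolute configuration, and for that the C2 hydroxymethyl group is freed (13 to 14) to serve as anchor.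

**Ring (key disconnection).** All six ring carbons of 12 are disconnected at once across C3–C4, C5–C6 and C6–C1. This leads to carbene complex 9 (C3 with its methoxy group, C2, C1 and both attached chains), pent-1-en-4-yne 10 (C4, C5 and the allyl group) and a carbonyl ligand of 9 (C6 and its oxygen). The neighbouring cuts, stepwise allylation, alkenylation and hydroxymethylation of a preformed arene, would need three C–C bonds on a crowded ring with ortho/meta selectivity problems. Here all positions are fixed by the mechanism, and the C6 phenol and C3 methyl ether emerge already differentiated. The forward reaction must insert the alkyne in one orientation and incorporate CO before other cyclisation modes intervene.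

**Carbene complex.** Complex 9 is cut at the Cr=C carbon into hexacarbonylchromium 6 and the dienyl unit of bromide 5. Bromide 5 comes from alcohol 4, ester 3, and finally (E)-oct-2-enal 1 and bromophosphonate 2 by cutting C2=C3 of the diene (olefination). An olefination that puts bromine trans to the chain is chosen over dibromo-olefination and selective exchange because the geometry of C2=C1 in 9 is then fixed by a known selectivity rule. The forward sequence must keep this geometry through bromine–lithium exchange.

## Roads not taken

**Alternative 1: intramolecular Darzens closure.** The cut is through C4–C5 and the C5–O oxirane bond. In the forward step the enolate of the open-chain α-bromo ketone aldehyde A2 adds to its C4 aldehyde, and the alkoxide displaces bromide to give epoxy enone A1.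
- Merits: ring and oxirane form in one operation, no stoichiometric metal is used, there is no aromatic detour, and the C3 oxygen never passes through a ketone. The absolute configuration can descend from one early centre (C3). In these respects it is better than the chosen plan.
- Weak points: A2 needs a stereodefined tetrasubstituted C1=C2 alkene with four different carbon substituents in an open chain. Its α-silyloxy aldehyde can epimerise under the basic closure. One existing centre must control two new ones (C4 and quaternary C5) through an aldol whose halohydrin must also have the anti arrangement needed for displacement. A1 still requires the C6 reduction and the side-chain metathesis of the chosen route.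
- Comparison: the chosen plan sets against this the certainty with which the benzannulation places every substituent, and a four-step access to its precursor 9.

**Alternative 2: tandem ring-closing enyne metathesis and cross-metathesis.** The cut is through ring C1=C2 and the C1'=C2' bond of the heptenyl group. A ruthenium alkylidene carrying C2'–C7' adds to the terminal alkyne of enyne A4, and the resulting vinylcarbene closes onto the 1,1-disubstituted alkene to give the protected target A3.
- Merits: it is the most convergent idea, catalytic in metal, and builds ring and diene together. A3 already carries the complete acid chain, so no metathesis is needed next to a finished diene. All four stereocentres would be set by reagent-controlled acyclic chemistry, so no ring reduction has to be steered. On these points it is better than the chosen plan.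
- Weak points: A4 is an open chain with four contiguous stereocentres including the quaternary oxirane carbon, and would take far more steps than 9 plus 10. The closure must form a tetrasubstituted ring alkene from a hindered carbene and a 1,1-disubstituted alkene, in competition with initiation at the alkene, endo closure, simple enyne cross-metathesis and attack on the enoate. The new C1'=C2' geometry is not assured.
- Comparison: the chosen plan sets a short, well-charted ring synthesis against a risky late step on a costly intermediate, and accepts two substrate-controlled reductions in exchange.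

**Alternative 3: carbene-catalysed crossed benzoin closing C5–C6.** The cut is through C5–C6. A chiral triazolium-derived carbene turns the enal of keto enal A6 into its Breslow intermediate, which adds to the C5 ketone to give α-ketol A5 with the C5 hydroxyl trans to the C4 silyloxy group.
- Merits: the quaternary centre is made catalytically without metal. C3 and C4 can come from the chiral pool. The acid chain would later be made by Wittig olefination, which is reliably E-selective and avoids metathesis beside the diene, a point where it is at least as good as the chosen plan.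
- Weak points: an enal-derived Breslow intermediate can react as a homoenolate, and here the C3 silyloxy group is placed for vinylogous β-elimination. Catalyst control must override two resident stereocentres. A5 is far from the target: the oxirane must still be closed by displacement at C4 after selective desilylation and sulfonylation, C6 must be reduced (the same open question as in the chosen route), and the protected hydroxyethyl arm must be deprotected by an oxidant in the presence of the diene, oxidised and olefinated. A6 also needs the tetrasubstituted alkene geometry.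
- Comparison: the chosen plan is much shorter after its key step and builds the oxirane in one enantioselective step.

Key step: step 5

Assumption 1: phosphonate 2 is treated as purchasable; otherwise it is made by α-bromination of the commercial bis(2,2,2-trifluoroethyl) phosphonoacetate.

Assumption 2: L-(+)-diisopropyl tartrate is assumed to direct the peroxide to the face that gives 15; if the sense is opposite, the D-(−) ester is used with no other change.

## Route

Step 1
Reactants: 1 (E)-oct-2-enal; 2 methyl 2-[bis(2,2,2-trifluoroethoxy)phosphoryl]-2-bromoacetate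
Product: 3 methyl (2E,4E)-2-bromodeca-2,4-dienoate
Conditions: KOt-Bu, 18-crown-6, THF, −78 °C
Reagents that add atoms: none
Why: Horner–Wadsworth–Emmons olefination of the Still–Gennari type; the trifluoroethyl phosphonate makes elimination from the kinetic adduct fast, so the ester ends cis to the chain and bromine trans to it (2E), while the 4E alkene of 1 is untouched. This geometry later places the carbene carbon trans to the heptenyl chain.

Step 2
Reactants: 3 methyl (2E,4E)-2-bromodeca-2,4-dienoate
Product: 4 (2E,4E)-2-bromodeca-2,4-dien-1-ol
Conditions: i-Bu2AlH (2.2 equiv), CH2Cl2, −78 °C; aq. potassium sodium tartrate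
Reagents that add atoms: none
Why: 1,2-Reduction of a conjugated ester by an aluminium hydride at low temperature; the vinyl bromide and both alkene geometries are inert.

Step 3
Reactants: 4 (2E,4E)-2-bromodeca-2,4-dien-1-ol
Product: 5 [(2E,4E)-2-bromodeca-2,4-dienoxy]tri(propan-2-yl)silane
Conditions: i-Pr3SiCl, imidazole, DMF, rt
Reagents that add atoms: chlorotri(propan-2-yl)silane, CC(C)[Si](Cl)(C(C)C)C(C)C
Why: Standard silylation of a primary allylic alcohol. The triisopropylsilyl group is chosen over smaller silyl groups because it resists migration from oxygen to the adjacent carbanion in step 4 and survives steps 4 to 6.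

Step 4
Reactants: 5 [(2E,4E)-2-bromodeca-2,4-dienoxy]tri(propan-2-yl)silane; 6 hexacarbonylchromium
Product: 9 pentacarbonyl[(2E,4E)-1-methoxy-2-{[tri(propan-2-yl)silyloxy]methyl}deca-2,4-dienylidene]chromium, via dienyllithium 7 (not isolated), via lithium acylchromate 8 (not isolated)
Conditions: t-BuLi (2.05 equiv), Et2O, −78 °C; Cr(CO)6, Et2O, −78 → 0 °C; MeOTf, CH2Cl2, 0 °C
Reagents that add atoms: methyl trifluoromethanesulfonate, COS(=O)(=O)C(F)(F)F
Why: Fischer carbene synthesis; bromine–lithium exchange with retention of alkene geometry gives 7, which adds to a carbonyl ligand of 6 to give acylate 8, and the hard methylating agent alkylates oxygen. Low temperature and the bulky silyl ether suppress elimination or silyl shift in 7.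

Step 5
Reactants: 9 pentacarbonyl[(2E,4E)-1-methoxy-2-{[tri(propan-2-yl)silyloxy]methyl}deca-2,4-dienylidene]chromium; 10 pent-1-en-4-yne
Product: 12 2-allyl-6-[(E)-hept-1-enyl]-4-methoxy-5-{[tri(propan-2-yl)silyloxy]methyl}phenol, via tricarbonylchromium arene complex 11 (not isolated)
Conditions: 10 (2 equiv), THF (0.05 M), 50 °C, sealed vessel, argon; then air, CH2Cl2, rt
Reagents that add atoms: none
Why: Dötz benzannulation of an alkenyl(methoxy)carbene complex of zerovalent chromium with a terminal alkyne, which is the closest known reaction type and applies directly. Thermal loss of one CO from 9 opens a site for 10, which inserts into the Cr=C bond with its allyl-bearing carbon away from the carbene carbon (C3–C4 formed); CO insertion into the resulting vinylcarbene gives a chromium-bound dienylketene (C5–C6 formed). The ring is closed by thermal disrotatory 6π-electrocyclisation of this ketene onto the alkenyl CH (C6–C1 formed), and tautomerisation through the C1 hydrogen gives the phenol as its Cr(CO)3 complex 11, which air decomplexes to 12. No stereocentre is created. The step needs regioselective insertion, secured by the steric difference between the two ends of a terminal alkyne, and phenol formation in preference to five-membered-ring products, favoured by the alkenyl (not aryl) carbene, by THF and by the free CH at the ring-closing terminus. The E geometry of C2=C1 in 9 holds the carbene carbon trans to the heptenyl chain, so the complex cannot cyclise onto its own diene before the alkyne arrives. The isolated alkene of 10 and the distal alkene of 9 are spectators.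

Step 6
Reactants: 12 2-allyl-6-[(E)-hept-1-enyl]-4-methoxy-5-{[tri(propan-2-yl)silyloxy]methyl}phenol
Product: 13 2-allyl-6-[(E)-hept-1-enyl]-4,4-dimethoxy-5-{[tri(propan-2-yl)silyloxy]methyl}cyclohexa-2,5-dien-1-one
Conditions: PhI(OAc)2, MeOH, 0 °C
Reagents that add atoms: methanol, CO
Why: Hypervalent-iodine oxidation of a 4-methoxyphenol; the cation is captured by methanol at the methoxy-bearing para carbon, giving the quinone monoketal with the ketone at C6 and the ketal at C3. Alkenes and the silyl ether are inert at 0 °C.

Step 7
Reactants: 13 2-allyl-6-[(E)-hept-1-enyl]-4,4-dimethoxy-5-{[tri(propan-2-yl)silyloxy]methyl}cyclohexa-2,5-dien-1-one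
Product: 14 2-allyl-6-[(E)-hept-1-enyl]-5-(hydroxymethyl)-4,4-dimethoxycyclohexa-2,5-dien-1-one
Conditions: Bu4NF, AcOH (1:1), THF, 0 °C → rt
Reagents that add atoms: none
Why: Fluoride cleavage of a primary silyl ether; the acetic acid buffer protects the base-sensitive dienone and the ketal. The free hydroxymethyl group is the anchor for step 8.

Step 8
Reactants: 14 2-allyl-6-[(E)-hept-1-enyl]-5-(hydroxymethyl)-4,4-dimethoxycyclohexa-2,5-dien-1-one
Product: 15 (1R,6S)-1-allyl-3-[(E)-hept-1-enyl]-4-(hydroxymethyl)-5,5-dimethoxy-7-oxabicyclo[4.1.0]hept-3-en-2-one
Conditions: Ph3COOH, NaN(SiMe3)2, L-(+)-diisopropyl tartrate, toluene, −78 → −50 °C; aq. NH4Cl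
Reagents that add atoms: triphenylmethyl hydroperoxide, OOC(c1ccccc1)(c1ccccc1)c1ccccc1
Why: Weitz–Scheffer nucleophilic epoxidation in its tartrate-mediated, hydroxyl-directed form; the sodium alkoxide of the C2 hydroxymethyl group, sodium tartrate and the bulky peroxide anion form an aggregate that delivers the peroxide to one face of C4, and closure of the enolate on the O–O bond sets C4 and C5 together as the cis-fused oxirane. Only C4=C5 reacts because its β-carbon bears hydrogen, whereas C2 of the other enone is fully substituted.

Step 9
Reactants: 15 (1R,6S)-1-allyl-3-[(E)-hept-1-enyl]-4-(hydroxymethyl)-5,5-dimethoxy-7-oxabicyclo[4.1.0]hept-3-en-2-one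
Product: 16 (1S,2R,6S)-1-allyl-3-[(E)-hept-1-enyl]-4-(hydroxymethyl)-5,5-dimethoxy-7-oxabicyclo[4.1.0]hept-3-en-2-ol
Conditions: i-Bu2AlH (3 equiv), THF, −78 °C; aq. potassium sodium tartrate
Reagents that add atoms: none
Why: 1,2-Reduction of the enone carbonyl (its β-carbon is fully substituted). The oxirane oxygen stands nearly perpendicular to the carbonyl plane on the lower face, and an aluminium hydride bound to it should deliver hydride to C6 from that face through a five-membered transition state, giving the C6 hydroxyl trans to the epoxide, the sense usually found for this reagent with epoxy ketones of the quinone monoketal type.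

Step 10
Reactants: 16 (1S,2R,6S)-1-allyl-3-[(E)-hept-1-enyl]-4-(hydroxymethyl)-5,5-dimethoxy-7-oxabicyclo[4.1.0]hept-3-en-2-ol
Product: 17 (1S,5R,6S)-6-allyl-4-[(E)-hept-1-enyl]-5-hydroxy-3-(hydroxymethyl)-7-oxabicyclo[4.1.0]hept-3-en-2-one
Conditions: pyridinium p-toluenesulfonate (cat.), acetone/H2O (10:1), 0 °C → rt
Reagents that add atoms: water, O
Why: Acid-catalysed ketal hydrolysis; ionisation at C3 is assisted by the adjoining diene, so a weak acid suffices, while the oxirane and the C6 carbinol (whose cation would sit beside the electron-poor oxirane carbon) are not ionised. No stereocentre is touched.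

Step 11
Reactants: 17 (1S,5R,6S)-6-allyl-4-[(E)-hept-1-enyl]-5-hydroxy-3-(hydroxymethyl)-7-oxabicyclo[4.1.0]hept-3-en-2-one
Product: 18 (1S,2R,5R,6R)-1-allyl-3-[(E)-hept-1-enyl]-4-(hydroxymethyl)-7-oxabicyclo[4.1.0]hept-3-ene-2,5-diol
Conditions: NaBH4, CeCl3·7H2O, MeOH, −78 °C
Reagents that add atoms: none
Why: Luche 1,2-reduction of the dienone; hydride attacks C3 anti to the C4–O bond of the oxirane (upper face, past C4–H), the Felkin–Anh and steric preference, giving the C3 hydroxyl cis to the epoxide. Conjugate reduction and epoxide opening are not expected at −78 °C.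

Step 12
Reactants: 18 (1S,2R,5R,6R)-1-allyl-3-[(E)-hept-1-enyl]-4-(hydroxymethyl)-7-oxabicyclo[4.1.0]hept-3-ene-2,5-diol; 19 2-methylprop-2-enal
Product: 20 (E)-4-[(1S,2R,5R,6R)-3-[(E)-hept-1-enyl]-2,5-dihydroxy-4-(hydroxymethyl)-7-oxabicyclo[4.1.0]hept-3-en-1-yl]-2-methylbut-2-enal
Conditions: 19 (10 equiv), second-generation Grubbs catalyst (H2IMes)(PCy3)Cl2Ru=CHPh (5–10 mol %), CH2Cl2, 40 °C
Reagents that add atoms: none
Why: Olefin cross-metathesis; the ruthenium carbene initiates at the unhindered monosubstituted alkene and exchanges with the 1,1-disubstituted enal, which does not homodimerise, and the trisubstituted product forms under thermodynamic control as the E isomer. The tetrasubstituted ring alkene is inert and the heptenyl alkene is shielded by the fully substituted C1; free hydroxyls and the epoxide are tolerated.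

Step 13
Reactants: 20 (E)-4-[(1S,2R,5R,6R)-3-[(E)-hept-1-enyl]-2,5-dihydroxy-4-(hydroxymethyl)-7-oxabicyclo[4.1.0]hept-3-en-1-yl]-2-methylbut-2-enal
Product: 21 (E)-4-[(1S,2R,5R,6R)-3-[(E)-hept-1-enyl]-2,5-dihydroxy-4-(hydroxymethyl)-7-oxabicyclo[4.1.0]hept-3-en-1-yl]-2-methylbut-2-enoic acid
Conditions: NaClO2, NaH2PO4, 2-methylbut-2-ene, t-BuOH/H2O, 0 °C → rt
Reagents that add atoms: sodium chlorite, [Na+].[O-]Cl=O
Why: Pinnick oxidation; chlorous acid converts the conjugated aldehyde to the acid near pH 4 without touching alcohols, epoxide or alkenes, and the alkene scavenger removes hypochlorous acid before it can add to the diene. No base is present, so epoxide migration is avoided.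

## Compound list

1 | (E)-oct-2-enal | CCCCC/C=C/C=O | starting material
2 | methyl 2-[bis(2,2,2-trifluoroethoxy)phosphoryl]-2-bromoacetate | COC(=O)C(Br)P(=O)(OCC(F)(F)F)OCC(F)(F)F | starting material
3 | methyl (2E,4E)-2-bromodeca-2,4-dienoate | CCCCC/C=C/C=C(/Br)C(=O)OC | intermediate
4 | (2E,4E)-2-bromodeca-2,4-dien-1-ol | CCCCC/C=C/C=C(/Br)CO | intermediate
5 | [(2E,4E)-2-bromodeca-2,4-dienoxy]tri(propan-2-yl)silane | CCCCC/C=C/C=C(/Br)CO[Si](C(C)C)(C(C)C)C(C)C | intermediate
6 | hexacarbonylchromium, Cr(CO)6 | O=C=[Cr](=C=O)(=C=O)(=C=O)(=C=O)=C=O | starting material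
7 | [(2Z,4E)-1-[tri(propan-2-yl)silyloxy]deca-2,4-dien-2-yl]lithium | CCCCC/C=C/C=C(/[Li])CO[Si](C(C)C)(C(C)C)C(C)C | intermediate
8 | lithium pentacarbonyl[(2E,4E)-2-{[tri(propan-2-yl)silyloxy]methyl}deca-2,4-dienoyl]chromate | [Li+].[O-]C(=[Cr](=C=O)(=C=O)(=C=O)(=C=O)=C=O)/C(CO[Si](C(C)C)(C(C)C)C(C)C)=C/C=C/CCCCC | intermediate
9 | pentacarbonyl[(2E,4E)-1-methoxy-2-{[tri(propan-2-yl)silyloxy]methyl}deca-2,4-dienylidene]chromium | COC(=[Cr](=C=O)(=C=O)(=C=O)(=C=O)=C=O)/C(CO[Si](C(C)C)(C(C)C)C(C)C)=C/C=C/CCCCC | intermediate
10 | pent-1-en-4-yne | C=CCC#C | starting material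
11 | tricarbonyl(η6-arene)chromium complex of phenol 12 (arene and Cr(CO)3 fragment written side by side) | COc1cc(CC=C)c(O)c(/C=C/CCCCC)c1CO[Si](C(C)C)(C(C)C)C(C)C.O=C=[Cr](=C=O)=C=O | intermediate
12 | 2-allyl-6-[(E)-hept-1-enyl]-4-methoxy-5-{[tri(propan-2-yl)silyloxy]methyl}phenol | COc1cc(CC=C)c(O)c(/C=C/CCCCC)c1CO[Si](C(C)C)(C(C)C)C(C)C | intermediate
13 | 2-allyl-6-[(E)-hept-1-enyl]-4,4-dimethoxy-5-{[tri(propan-2-yl)silyloxy]methyl}cyclohexa-2,5-dien-1-one | COC1(OC)C=C(CC=C)C(=O)C(/C=C/CCCCC)=C1CO[Si](C(C)C)(C(C)C)C(C)C | intermediate
14 | 2-allyl-6-[(E)-hept-1-enyl]-5-(hydroxymethyl)-4,4-dimethoxycyclohexa-2,5-dien-1-one | COC1(OC)C=C(CC=C)C(=O)C(/C=C/CCCCC)=C1CO | intermediate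
15 | (1R,6S)-1-allyl-3-[(E)-hept-1-enyl]-4-(hydroxymethyl)-5,5-dimethoxy-7-oxabicyclo[4.1.0]hept-3-en-2-one | CCCCC/C=C/C1=C(CO)C(OC)(OC)[C@H]2O[C@@]2(CC=C)C1=O | intermediate
16 | (1S,2R,6S)-1-allyl-3-[(E)-hept-1-enyl]-4-(hydroxymethyl)-5,5-dimethoxy-7-oxabicyclo[4.1.0]hept-3-en-2-ol (hydroxyl trans to the oxirane oxygen) | CCCCC/C=C/C1=C(CO)C(OC)(OC)[C@H]2O[C@@]2(CC=C)[C@@H]1O | intermediate
17 | (1S,5R,6S)-6-allyl-4-[(E)-hept-1-enyl]-5-hydroxy-3-(hydroxymethyl)-7-oxabicyclo[4.1.0]hept-3-en-2-one | CCCCC/C=C/C1=C(CO)C(=O)[C@H]2O[C@@]2(CC=C)[C@@H]1O | intermediate
18 | (1S,2R,5R,6R)-1-allyl-3-[(E)-hept-1-enyl]-4-(hydroxymethyl)-7-oxabicyclo[4.1.0]hept-3-ene-2,5-diol | CCCCC/C=C/C1=C(CO)[C@@H](O)[C@H]2O[C@@]2(CC=C)[C@@H]1O | intermediate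
19 | 2-methylprop-2-enal (methacrolein) | C=C(C)C=O | starting material
20 | (E)-4-[(1S,2R,5R,6R)-3-[(E)-hept-1-enyl]-2,5-dihydroxy-4-(hydroxymethyl)-7-oxabicyclo[4.1.0]hept-3-en-1-yl]-2-methylbut-2-enal | CCCCC/C=C/C1=C(CO)[C@@H](O)[C@H]2O[C@@]2(C/C=C(\C)C=O)[C@@H]1O | intermediate
21 | (E)-4-[(1S,2R,5R,6R)-3-[(E)-hept-1-enyl]-2,5-dihydroxy-4-(hydroxymethyl)-7-oxabicyclo[4.1.0]hept-3-en-1-yl]-2-methylbut-2-enoic acid | CCCCC/C=C/C1=C(CO)[C@@H](O)[C@H]2O[C@@]2(C/C=C(\C)C(=O)O)[C@@H]1O | target

## Step count and least certain steps

Total step count: 13. Longest linear sequence: 13 steps (1 to 21).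

**Step 5 (key step).** CO insertion may fail to keep pace with the alkyne-inserted vinylcarbene, because the carbon next to the carbene centre carries the bulky silyloxymethyl group. Material would then be diverted to non-aromatic cyclisation or to oligomerisation of the volatile enyne. Air oxidation of the electron-rich phenol during decomplexation is a second loss. Fallback: the same dienylketene is generated without chromium by a Moore-type ring expansion. Bromide 5 is lithiated as in step 4 and added to the carbonyl next to the ring CH of 3-allylcyclobut-3-ene-1,2-dione F1 (from a dialkyl squarate by allyl addition, reduction and hydrolysis). The alkoxide is methylated in the same flask with MeOTf to give 2-allyl-4-methoxy-4-dienylcyclobut-2-en-1-one F2. Heating F2 in toluene opens the four-membered ring to the dienylketene, which closes and tautomerises. The fallback sets out from 5 and returns at 12.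

**Step 8.** Facial discrimination may be insufficient, or delivery may go to the opposite face, because the anchoring alkoxide on C2 must reach C4 across the ketal carbon while C1 carries a flexible chain. Slow conversion of the trisubstituted, cross-conjugated enone is a second risk. Fallback: induction is moved from hydroxyl templating to chiral ion pairing on the protected substrate. Silyl ether 13 is epoxidised under phase transfer (N-benzylcinchonidinium chloride or its pseudo-enantiomer, t-BuOOH, aq. NaOH, toluene) to the silyl-protected epoxy ketone F3, which is desilylated with Bu4NF/AcOH. The fallback sets out from 13 and returns at 15.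

**Step 9.** Facial selectivity may be poor or reversed: hydride held on the carbonyl oxygen may be delivered from the upper face faster than an oxirane-bound aluminium hydride delivers from below. Fallback: the cis isomer is made on purpose and inverted. Ketone 15 is reduced with LiB(s-Bu)3H (THF, −78 °C), which attacks opposite the oxirane oxygen, to the C6-epimeric diol F4. Mitsunobu reaction with 4-nitrobenzoic acid (PPh3, diisopropyl azodicarboxylate) esterifies both hydroxyls, the secondary one with inversion, to give bis(4-nitrobenzoate) F5. Methanolysis (K2CO3, MeOH, 0 °C) releases the diol. The fallback sets out from 15 and returns at 16.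

**Step 12.** Once the allyl group is consumed, the ruthenium methylidene may attack the disubstituted alkene of the heptenyl diene and truncate the chain, or the catalyst may be held by the triol so that conversion stalls. Fallback: oxidative cleavage and olefination replace metathesis. Triol 18 is dihydroxylated at the unhindered monosubstituted alkene (OsO4 cat., N-methylmorpholine N-oxide, acetone/H2O) to pentaol F6. Cleavage with NaIO4 gives aldehyde F7, expected to rest as its lactol with the C6 hydroxyl. Wittig olefination with the stabilised ylide 2-(triphenylphosphoranylidene)propanal in toluene gives the E-enal. Selectivity of the osmylation over the diene is the weak point of this fallback. It sets out from 18 and returns at 20.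

## Further compounds

F1 | step 5 | 3-allylcyclobut-3-ene-1,2-dione | C=CCC1=CC(=O)C1=O
F2 | step 5 | 2-allyl-4-methoxy-4-[(2E,4E)-1-[tri(propan-2-yl)silyloxy]deca-2,4-dien-2-yl]cyclobut-2-en-1-one | COC1(C=C(CC=C)C1=O)/C(CO[Si](C(C)C)(C(C)C)C(C)C)=C/C=C/CCCCC
F3 | step 8 | (1R,6S)-1-allyl-3-[(E)-hept-1-enyl]-5,5-dimethoxy-4-{[tri(propan-2-yl)silyloxy]methyl}-7-oxabicyclo[4.1.0]hept-3-en-2-one | CCCCC/C=C/C1=C(CO[Si](C(C)C)(C(C)C)C(C)C)C(OC)(OC)[C@H]2O[C@@]2(CC=C)C1=O
F4 | step 9 | (1S,2S,6S)-1-allyl-3-[(E)-hept-1-enyl]-4-(hydroxymethyl)-5,5-dimethoxy-7-oxabicyclo[4.1.0]hept-3-en-2-ol (hydroxyl cis to the oxirane oxygen) | CCCCC/C=C/C1=C(CO)C(OC)(OC)[C@H]2O[C@@]2(CC=C)[C@H]1O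
F5 | step 9 | [(1S,2R,6S)-1-allyl-3-[(E)-hept-1-enyl]-5,5-dimethoxy-2-(4-nitrobenzoyloxy)-7-oxabicyclo[4.1.0]hept-3-en-4-yl]methyl 4-nitrobenzoate | CCCCC/C=C/C1=C(COC(=O)c3ccc(cc3)[N+](=O)[O-])C(OC)(OC)[C@H]2O[C@@]2(CC=C)[C@@H]1OC(=O)c4ccc(cc4)[N+](=O)[O-]
F6 | step 12 | (1S,2R,5R,6R)-1-(2,3-dihydroxypropyl)-3-[(E)-hept-1-enyl]-4-(hydroxymethyl)-7-oxabicyclo[4.1.0]hept-3-ene-2,5-diol (both epimers at the side-chain carbinol) | CCCCC/C=C/C1=C(CO)[C@@H](O)[C@H]2O[C@@]2(CC(O)CO)[C@@H]1O
F7 | step 12 | 2-[(1S,2R,5R,6R)-3-[(E)-hept-1-enyl]-2,5-dihydroxy-4-(hydroxymethyl)-7-oxabicyclo[4.1.0]hept-3-en-1-yl]acetaldehyde | CCCCC/C=C/C1=C(CO)[C@@H](O)[C@H]2O[C@@]2(CC=O)[C@@H]1O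
A1 | alternative 1 | bis-silylated 5-allyl epoxycyclohexenone (C6 ketone), product of the Darzens closure | CCCCC/C=C/C1=C(CO[Si](C)(C)C(C)(C)C)[C@@H](O[Si](C)(C)C(C)(C)C)[C@H]2O[C@@]2(CC=C)C1=O
A2 | alternative 1 | open-chain α-bromo ketone aldehyde (C4 aldehyde, C3 silyl ether, C1=C2 alkene, C6 ketone, C5 bromide) | CCCCC/C=C/C(C(=O)C(Br)CC=C)=C(\CO[Si](C)(C)C(C)(C)C)[C@@H](O[Si](C)(C)C(C)(C)C)C=O
A3 | alternative 2 | protected target: C3/CH2OH acetonide, C6 triethylsilyl ether, methyl ester | CCCCC/C=C/C1=C2COC(C)(C)O[C@H]2[C@H]3O[C@@]3(C/C=C(\C)C(=O)OC)[C@@H]1O[Si](CC)(CC)CC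
A4 | alternative 2 | open-chain enyne: C6 propargylic triethylsilyl ether, C4–C5 oxirane with methyl ester chain, 5-methylidene-1,3-dioxane from C2/C3 | C=C1COC(C)(C)O[C@H]1[C@H]2O[C@@]2(C/C=C(\C)C(=O)OC)[C@H](O[Si](CC)(CC)CC)C#C
A5 | alternative 3 | cyclic tertiary α-ketol (C6 ketone, C5 hydroxyl trans to the C4 silyloxy group) | CCCCC/C=C/C1=C(CO[Si](C)(C)C(C)(C)C)[C@@H](O[Si](C)(C)C(C)(C)C)[C@H](O[Si](CC)(CC)CC)[C@](O)(CCOCc2ccc(OC)cc2)C1=O
A6 | alternative 3 | open-chain keto enal (C6 aldehyde on C1=C2, C5 ketone) | CCCCC/C=C/C(C=O)=C(\CO[Si](C)(C)C(C)(C)C)[C@@H](O[Si](C)(C)C(C)(C)C)[C@H](O[Si](CC)(CC)CC)C(=O)CCOCc1ccc(OC)cc1
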